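I read the four flasks at 3.0 h, twice as long as the last reading of the earlier runs, so what I want is where each one stops.

common to all: second substrate 100 mM; catalyst 40 µM

| run | starting material | partner | remark | time |
|---|---|---|---|---|
| dawn | 15 mM | 16 mM | run made earlier |  |
| winter | 60 mM | 16 mM | run made earlier |  |
| noon | 120 mM | 16 mM | run made earlier |  |
| Saturday's | 20 mM | 16.0 mM |  | 3.0 h |
| Thursday's | 40 mM | 16.0 mM |  | 3.0 h |
| Wednesday's | 80 mM | 16.0 mM |  | 3.0 h |
| Sunday's | 150 mM | 16.0 mM |  | 3.0 h |

| run | time / min | target / % | starting material / % |
|---|---|---|---|
| dawn | 8.00 | 11.8 | 86.3 |
| dawn | 25.0 | 24.7 | 74.3 |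
| dawn | 40.0 | 31.9 | 68.6 |
| dawn | 60.0 | 35.5 | 64.4 |
| dawn | 90.0 | 37.0 | 60.2 |
| winter | 8.00 | 10.3 | 90.6 |
| winter | 25.0 | 14.8 | 84.4 |
| winter | 40.0 | 17.9 | 82.8 |
| winter | 60.0 | 19.3 | 80.8 |
| winter | 90.0 | 19.8 | 78.9 |
| noon | 8.00 | 6.6 | 93.0 |
| noon | 25.0 | 10.9 | 90.2 |
| noon | 40.0 | 11.7 | 90.0 |
| noon | 60.0 | 13.3 | 88.6 |
| noon | 90.0 | 13.4 | 89.7 |

(scatter of a reading: 1 percentage point)

- the numbers in the tables scatter with a standard deviation of 1 percentage point
- a reading or a percentage of target counts all its forms, free or not
- "hardly changes" means that all values lie within two and a half points (for a concentration: within two and a half percent of the largest)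

* amount of target at the end, in percent of the starting material charged for Saturday's, Thursday's, Wednesday's, Sunday's, in this order
* the course of these numbers from the first flask to the last (rises, then falls / hardly changes / falls all the way / rises all the way / falls, then rises)

The winter run reads 19.3% of target at 60.0 min and 19.8% at 90.0 min, with 78.9% of its starting material still there, so I read a plateau of 11.9 mM, with the scatter of that reading. I bracket Wednesday's flask. From above: target and starting material add up to about the charge, so I count one partner per target, which makes partner the limiting reagent and caps Wednesday's at 16.0 mM, or 20.0%. From below: with a larger charge, Wednesday's should capture at least the winter run's amount, or 14.8%.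

To tighten this, I suppose that partner also disappears by a second way that uses no starting material, so that at each moment the captured share is [starting material]/([starting material] + h). Here h is the crossing charge, the [starting material] at which capture and loss run level, and the winter reading puts it at 18.7 mM, with that reading's scatter. Summed over a run, with A the charge of starting material, partner charge = target + h·ln(A/(A − target)). Entering the lower bound gives 13.0 mM, and entering that gives 12.7 mM. The first entry is smaller than the answer it returns, and the larger second entry returns a smaller answer, so I take the two answers as the edges of my estimate. My bracket for Wednesday's is therefore 15.9% to 16.2%. Target in mM stays capped while the charge grows, so I expect the percentages to fall.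

The forecast gives 35%, 25.5%, 16% and 10%, course falls all the way, on other grounds than mine: “This looks like a reversible 1:1 reaction”. Its Wednesday's value is lower than my upper edge and higher than my lower edge, so it stands inside the bracket.

The flasks give 37.6%, 26.0%, 15.9% and 9.41%, course falls all the way.

    starting material + partner + catalyst → catalyst + target (k = 2.09 × 10⁶ /M²/h)
    second substrate + partner + catalyst → catalyst + second product (k = 1.37 × 10⁵ /M²/h)
    catalyst ⇌ dormant form (K = 12.0, k = 0.278 /h)
    catalyst + target ⇌ idle complex, settled at all times (K = 140 /M)
    partner → decomposed reagent (k = 0.512 /h)

Wednesday's keeps 0.0406% of its partner at 3.00 h. The crossing charge of 18.7 mM puts that flask's partner loss at 3.23 mM, and its second product and decomposed reagent together stand at 3.26 mM. On Sunday's flask the same crossing charge gives a loss of 1.85 mM, and at 3.00 h that flask holds 0.646 mM of second product and 1.24 mM of decomposed reagent.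

All runs are simulated on assumed constants; noise was put on by code.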